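At 2.00 d and later I treated the red run as stopped, and at 1.04 d and later the violet run, though substrate still stood in both.

| setting | red | violet | flask |
|---|---|---|---|
| left-handed substrate | 20 mM | 20 mM | 20 mM |
| right-handed substrate | 20 mM | 20 mM | 20 mM |
| coupling partner | 40 mM | 40 mM | 40.0 mM |
| free catalyst | 67 µM | 150 µM | 100 µM |
| remark | run made earlier | run made earlier |  |
| time |  |  | 10 d |

| run | time / d | left-handed substrate / % | right-handed substrate / % |
|---|---|---|---|
| red | 0.833 | 36.9 | 38.4 |
| red | 2.00 | 38.1 | 36.6 |
| red | 4.00 | 37.1 | 36.8 |
| red | 6.00 | 36.2 | 36.4 |
| violet | 0.500 | 31.8 | 35.4 |
| violet | 1.04 | 32.5 | 31.8 |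
| violet | 2.50 | 31.1 | 32.1 |
| violet | 6.00 | 30.3 | 31.6 |

(scatter of a reading: 0.5 percentage points)

- part of the left-handed substrate and right-handed substrate charged together that has reacted at 10 d
- excess of left-handed product over right-handed product in the product at 10 d
- excess of right-handed substrate over left-handed substrate among what is left of the two at 10 d

- free catalyst is single-handed; left-handed substrate and right-handed substrate are mirror images of each other, charged as a racemate, each of them at the stated concentration
- the numbers in the tables scatter with a standard deviation of 0.5 percentage points
- on the list of suspects stand: coupling partner + free catalyst + right-handed substrate -> free catalyst + right-handed product; left-handed substrate <-> right-handed substrate; coupling partner + free catalyst + left-handed substrate -> free catalyst + left-handed product; 2 free catalyst <-> resting dimer; coupling partner <-> dormant form; free catalyst -> spent catalyst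
- an excess is the difference of the two amounts in percent of their sum
- an excess is below zero if the other one leads

With the two substrates equal, their pool s, a fraction of the charge, falls pseudo-first-order: ds/dt = −k[partner][catalyst]s, where k lumps the two coupling steps. Integrated, −ln s = k∫[partner][catalyst]dt. I called this dimensionless number the reach, Λ.

Over those later readings, s was 73.7% in the red run and 63.1% in the violet run. So Λ read 0.305 and 0.460. Between these runs, Λ went as the catalyst charge to the power n = 0.511, a reading.

For the flask, I reckoned the reach, meaning the natural logarithms of pool its catalyst consumes before the stop, at 0.374. That put c at 31.2%.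

Was one number enough? Two runs left no spare reading to test n. The lead of the right-handed substrate averaged −0.53 percentage points in the red run and 0.53 points in the violet run, so I put eS at nil. But equal substrates suit a blind catalyst and fast interconversion alike, so Λ gave me no eP.

The forecast gave 31.5%, 4% and 0.8%, in its words: “I expect a small eP with a wide upper range”.

The flask gave c = 31.4%, eP = 96.0% and eS = 0%.

    coupling partner + free catalyst + right-handed substrate → free catalyst + right-handed product (k = 3900 M⁻² h⁻¹)
    left-handed substrate ⇌ right-handed substrate (k = 0.170 h⁻¹)
    coupling partner + free catalyst + left-handed substrate → free catalyst + left-handed product (k = 2.20 × 10⁵ M⁻² h⁻¹)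
    2 free catalyst ⇌ resting dimer, settled at all times (K = 73000 M⁻¹)
    coupling partner ⇌ dormant form (K = 12.0, k = 0.190 h⁻¹)
    free catalyst → spent catalyst (k = 0.230 h⁻¹)

Against my 31.2%, the flask's c stood at 31.4%. By that step alone, both ways together, the flask's substrates interconverted with a relaxation half-life of 0.0849 d, short against 10 d. The partner enters the integral to the first power, so for the neighbour charged with 68 mM of it I scaled Λ to 0.636. That reckoned c at 47.1%. The neighbour gave 46.9%, with eP at 95.6%.

The readings come from a simulation from invented constants; scatter was added.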